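**Plan**

1. Retrosynthesis: the C4 silyl ether and the two ester C–O bonds are cut first (acetate, then angelate) and both carbinols go back to ketones; this exposes a 1,5-diketone, whose C2–C2' bond (ring CH to exocyclic CH(CH3)) is cut last.
2. Enabling feature: the angelate carbon C1 of the cyclohexane and the acetoxy carbon C4' of the chain are 1,5-related through C2–C2'–C3'. C2–C2' is therefore the Michael bond between Cα of a cyclohexanone and Cβ of the crotonyl arm of (E)-6-methylhepta-2,5-dien-4-one, a dienone with no sp3 α-hydrogen.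
3. Forward: the cyclohexane ring is bought intact as 4,4-dimethoxycyclohexa-2,5-dienone (no ring is formed). Its second enone arm is stored as an enol acetate that fixes the enolate regiochemistry, and the C8 chain is then joined in one step, which completes the C15 skeleton.
4. Stereochemistry: only C5 (methyl) is set by catalysis (Cu-catalysed conjugate addition). C4 (L-Selectride, cis to CH3), C2 (Michael addition anti to C4–OTBS), C2' (lk topicity of the same step) and C1 (axial hydride delivery) are relayed from it; C4' is set by CBS reduction.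

Key step: step 8

Remark: ring atoms are numbered as in the target (C1 angelate carbon, C2 chain-bearing carbon, C4 carbinol, C5 methyl carbon; chain C1'–C7'); metal alkoxides that are only protonated on work-up are not numbered separately.

**Route**

Step 1
Reactants: 1 (E)-but-2-enal; 2 2-methylprop-1-en-1-ylmagnesium bromide
Product: 3 (E)-6-methylhepta-2,5-dien-4-ol (racemic)
Conditions: THF, −78 to 0 °C; aq. NH4Cl
Reagents that add atoms: none
Why: 1,2-addition of the alkenyl Grignard reagent to the enal carbonyl (Grignard addition); the carbinol configuration is irrelevant because it is oxidised in step 2.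

Step 2
Reactants: 3 (E)-6-methylhepta-2,5-dien-4-ol
Product: 4 (E)-6-methylhepta-2,5-dien-4-one
Conditions: activated MnO2, CH2Cl2, rt
Reagents that add atoms: none
Why: MnO2 oxidation of a bis-allylic alcohol should give the cross-conjugated dienone without isomerising the (E)-crotonyl unit.

Step 3
Reactants: 5 4,4-dimethoxycyclohexa-2,5-dien-1-one
Product: 7 (S)-4,4-dimethoxy-5-methylcyclohex-2-en-1-one, via methylzinc dienolate 6 (not isolated)
Conditions: Me2Zn (1.5 equiv), Cu(OTf)2 (2 mol %), BINOL-derived bis(1-phenylethyl)amine phosphoramidite (4 mol %, enantiomer chosen for 5S), toluene, −25 °C; aq. NH4Cl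
Reagents that add atoms: dimethylzinc, C[Zn]C
Why: Copper-catalysed asymmetric conjugate addition of a dialkylzinc to one of the two homotopic enone arms of the quinone monoketal (desymmetrisation) should set C5 under catalyst control, and the untouched second arm remains as the regiochemical marker for C2.

Step 4
Reactants: 7 (S)-4,4-dimethoxy-5-methylcyclohex-2-en-1-one
Product: 9 (S)-4,4-dimethoxy-5-methylcyclohex-1-en-1-yl acetate, via lithium enolate 8 (not isolated)
Conditions: L-Selectride (1.05 equiv), THF, −78 °C; then Ac2O, −78 to 0 °C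
Reagents that add atoms: acetic anhydride, CC(=O)OC(C)=O
Why: Conjugate hydride reduction of the β-unsubstituted cyclohexenone should give the C1–C2 enolate regiospecifically, and O-acetylation stores this regiochemistry as an enol acetate (reductive enolate trapping); no stereocenter is formed.

Step 5
Reactants: 9 (S)-4,4-dimethoxy-5-methylcyclohex-1-en-1-yl acetate
Product: 10 (S)-5-methyl-4-oxocyclohex-1-en-1-yl acetate
Conditions: PPTS (cat.), acetone–H2O, rt
Reagents that add atoms: water, O
Why: A dimethyl ketal hydrolyses under mild acid much faster than an enol acetate (ketal hydrolysis), which unveils the C4 ketone; the mild conditions are chosen to avoid enolisation at C5.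

Step 6
Reactants: 10 (S)-5-methyl-4-oxocyclohex-1-en-1-yl acetate
Product: 11 (4R,5S)-4-hydroxy-5-methylcyclohex-1-en-1-yl acetate
Conditions: L-Selectride (1.05 equiv), THF, −78 °C; aq. NH4Cl (non-oxidative work-up)
Reagents that add atoms: none
Why: The bulky hydride should attack the C4 ketone from the equatorial direction, as in the reduction of 2-methylcyclohexanones, giving the axial alcohol cis to the equatorial C5 methyl group (4R); at −78 °C the enol acetate should survive.

Step 7
Reactants: 11 (4R,5S)-4-hydroxy-5-methylcyclohex-1-en-1-yl acetate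
Product: 12 (4R,5S)-4-(tert-butyldimethylsilyloxy)-5-methylcyclohex-1-en-1-yl acetate
Conditions: TBSOTf, 2,6-lutidine, CH2Cl2, −78 to 0 °C
Reagents that add atoms: tert-butyldimethylsilyl trifluoromethanesulfonate, CC(C)(C)[Si](C)(C)OS(=O)(=O)C(F)(F)F
Why: Silyl triflate silylation of the hindered axial alcohol (silyl ether protection) installs the bulky group that shields one ring face in step 8.

Step 8
Reactants: 12 (4R,5S)-4-(tert-butyldimethylsilyloxy)-5-methylcyclohex-1-en-1-yl acetate; 4 (E)-6-methylhepta-2,5-dien-4-one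
Product: 15 (2S,4R,5S)-4-(tert-butyldimethylsilyloxy)-5-methyl-2-[(2R)-6-methyl-4-oxohept-5-en-2-yl]cyclohexan-1-one, via ring lithium enolate 13 (not isolated), via adduct lithium enolate 14 (not isolated)
Conditions: MeLi (2.05 equiv), THF, 0 °C; then 4 (0.9 equiv), −78 to −40 °C; AcOH, −78 °C
Reagents that add atoms: none
Why: Two equivalents of MeLi cleave the enol acetate to the regiodefined lithium enolate 13 (the acetyl group ends as tert-butoxide), which should add 1,4 to the crotonyl terminus of 4 through a closed, lithium-bridged eight-membered transition state to give chain enolate 14, protonated on quench. The closest known reaction type is the kinetic Michael addition of a preformed lithium ketone enolate, generated from an enol acetate, to an acyclic (E)-enone. No ring is closed; the step joins the C7 ring unit to the C8 chain and completes the C15 skeleton as a 1,5-diketone. C2 is controlled by the C4 silyloxy group, which is cis to the C5 methyl group: chair-like C–C bond formation on its face would be 1,3-diaxial to OTBS, so the acceptor should add to the opposite (Re) face and give the 2,4-trans, 2,5-trans (2S) ketone with an equatorial chain. C2' is controlled by the simple diastereoselection of an E(O)-enolate with an (E)-enone, a synclinal arrangement with the enolate hydrogen anti to the enone C=C and the β-methyl group turned away from ring C3 (lk, Re/Re), which leads to the syn adduct (2'R). The step needs 1,4- over 1,2-addition and attack at the crotonyl rather than the 3-methylbut-2-enoyl terminus: the β,β-disubstituted terminus is hindered, the dienone has no sp3 α-hydrogen to quench the enolate, a 1,2-aldolate should revert on warming to −40 °C, and the cold acid quench forestalls proton transfer and aldol closure of the 1,5-diketone.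

Step 9
Reactants: 15 (2S,4R,5S)-4-(tert-butyldimethylsilyloxy)-5-methyl-2-[(2R)-6-methyl-4-oxohept-5-en-2-yl]cyclohexan-1-one
Product: 16 (6R)-6-[(1S,2R,4S,5R)-5-(tert-butyldimethylsilyloxy)-2-hydroxy-4-methylcyclohexyl]-2-methylhept-2-en-4-one
Conditions: NaBH4, MeOH–CH2Cl2 (1:1), −78 °C
Reagents that add atoms: none
Why: At −78 °C borohydride should reduce the saturated cyclohexanone faster than the conjugated enone (chemoselective hydride reduction), and the small hydride should add along the axial trajectory of the chair with equatorial C2 chain, giving the equatorial (1R) alcohol trans to the chain.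

Step 10
Reactants: 16 (6R)-6-[(1S,2R,4S,5R)-5-(tert-butyldimethylsilyloxy)-2-hydroxy-4-methylcyclohexyl]-2-methylhept-2-en-4-one; 17 (Z)-2-methylbut-2-enoic acid (angelic acid)
Product: 19 (1R,2S,4R,5S)-4-(tert-butyldimethylsilyloxy)-5-methyl-2-[(2R)-6-methyl-4-oxohept-5-en-2-yl]cyclohexyl (Z)-2-methylbut-2-enoate, via mixed anhydride 18 (not isolated)
Conditions: 17, 2,4,6-trichlorobenzoyl chloride, Et3N, toluene, rt; then 16, 75 °C
Reagents that add atoms: none
Why: Yamaguchi-type esterification through the mixed anhydride without a nucleophilic catalyst should acylate the hindered alcohol while avoiding the addition–elimination pathway that isomerises angelates to tiglates; no stereocenter is touched.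

Step 11
Reactants: 19 (1R,2S,4R,5S)-4-(tert-butyldimethylsilyloxy)-5-methyl-2-[(2R)-6-methyl-4-oxohept-5-en-2-yl]cyclohexyl (Z)-2-methylbut-2-enoate
Product: 20 (1R,2S,4R,5S)-4-(tert-butyldimethylsilyloxy)-2-[(2R,4R)-4-hydroxy-6-methylhept-5-en-2-yl]-5-methylcyclohexyl (Z)-2-methylbut-2-enoate
Conditions: (S)-Me-CBS (0.2 equiv), catecholborane (1.5 equiv), toluene, −78 °C; aqueous work-up
Reagents that add atoms: none
Why: In the CBS reduction the oxazaborolidine should bind the ketone anti to the 2-methylpropenyl group (the large substituent) and deliver hydride to the Si face, giving the (4'R) allylic alcohol under reagent control; catecholborane at −78 °C should leave the alkenes and the angelate alone.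

Step 12
Reactants: 20 (1R,2S,4R,5S)-4-(tert-butyldimethylsilyloxy)-2-[(2R,4R)-4-hydroxy-6-methylhept-5-en-2-yl]-5-methylcyclohexyl (Z)-2-methylbut-2-enoate
Product: 21 (1R,2S,4R,5S)-2-[(2R,4R)-4-acetoxy-6-methylhept-5-en-2-yl]-4-(tert-butyldimethylsilyloxy)-5-methylcyclohexyl (Z)-2-methylbut-2-enoate
Conditions: Ac2O, pyridine, 0 °C to rt
Reagents that add atoms: acetic anhydride, CC(=O)OC(C)=O
Why: Acetylation of the secondary allylic alcohol under basic, non-ionising conditions (acylation) proceeds with retention at C4' and should not disturb the angelate.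

Step 13
Reactants: 21 (1R,2S,4R,5S)-2-[(2R,4R)-4-acetoxy-6-methylhept-5-en-2-yl]-4-(tert-butyldimethylsilyloxy)-5-methylcyclohexyl (Z)-2-methylbut-2-enoate
Product: 22 (1R,2S,4R,5S)-2-[(2R,4R)-4-acetoxy-6-methylhept-5-en-2-yl]-4-hydroxy-5-methylcyclohexyl (Z)-2-methylbut-2-enoate
Conditions: HF·pyridine, pyridine, THF, 0 °C to rt
Reagents that add atoms: none
Why: Buffered fluoride cleavage of the TBS ether (desilylation) should spare the allylic acetate and the angelate and should not promote acyl migration.

**Compound list**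

1 | (E)-but-2-enal | C/C=C/C=O | starting material
2 | 2-methylprop-1-en-1-ylmagnesium bromide | CC(C)=C[Mg]Br | starting material
3 | (E)-6-methylhepta-2,5-dien-4-ol (racemic) | C/C=C/C(O)C=C(C)C | intermediate
4 | (E)-6-methylhepta-2,5-dien-4-one | C/C=C/C(=O)C=C(C)C | intermediate
5 | 4,4-dimethoxycyclohexa-2,5-dien-1-one | COC1(OC)C=CC(=O)C=C1 | starting material
6 | methylzinc (3S)-4,4-dimethoxy-3-methylcyclohexa-1,5-dien-1-olate | C[Zn]OC1=C[C@H](C)C(OC)(OC)C=C1 | intermediate
7 | (S)-4,4-dimethoxy-5-methylcyclohex-2-en-1-one | O=C1C=CC(OC)(OC)[C@@H](C)C1 | intermediate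
8 | lithium (5S)-4,4-dimethoxy-5-methylcyclohex-1-en-1-olate | [Li]OC1=CCC(OC)(OC)[C@@H](C)C1 | intermediate
9 | (S)-4,4-dimethoxy-5-methylcyclohex-1-en-1-yl acetate | CC(=O)OC1=CCC(OC)(OC)[C@@H](C)C1 | intermediate
10 | (S)-5-methyl-4-oxocyclohex-1-en-1-yl acetate | CC(=O)OC1=CCC(=O)[C@@H](C)C1 | intermediate
11 | (4R,5S)-4-hydroxy-5-methylcyclohex-1-en-1-yl acetate | CC(=O)OC1=CC[C@@H](O)[C@@H](C)C1 | intermediate
12 | (4R,5S)-4-(tert-butyldimethylsilyloxy)-5-methylcyclohex-1-en-1-yl acetate | CC(=O)OC1=CC[C@@H](O[Si](C)(C)C(C)(C)C)[C@@H](C)C1 | intermediate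
13 | lithium (4R,5S)-4-(tert-butyldimethylsilyloxy)-5-methylcyclohex-1-en-1-olate | [Li]OC1=CC[C@@H](O[Si](C)(C)C(C)(C)C)[C@@H](C)C1 | intermediate
14 | lithium dienolate of 15 (O-lithio 6-methylhepta-3,5-dien-4-olate chain on the ring ketone) | O=C1C[C@H](C)[C@H](O[Si](C)(C)C(C)(C)C)C[C@H]1[C@H](C)C=C(O[Li])C=C(C)C | intermediate
15 | (2S,4R,5S)-4-(tert-butyldimethylsilyloxy)-5-methyl-2-[(2R)-6-methyl-4-oxohept-5-en-2-yl]cyclohexan-1-one | O=C1C[C@H](C)[C@H](O[Si](C)(C)C(C)(C)C)C[C@H]1[C@H](C)CC(=O)C=C(C)C | intermediate
16 | (6R)-6-[(1S,2R,4S,5R)-5-(tert-butyldimethylsilyloxy)-2-hydroxy-4-methylcyclohexyl]-2-methylhept-2-en-4-one | O[C@@H]1C[C@H](C)[C@H](O[Si](C)(C)C(C)(C)C)C[C@H]1[C@H](C)CC(=O)C=C(C)C | intermediate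
17 | (Z)-2-methylbut-2-enoic acid (angelic acid) | C/C=C(/C)C(=O)O | starting material
18 | (Z)-2-methylbut-2-enoic 2,4,6-trichlorobenzoic anhydride | C/C=C(/C)C(=O)OC(=O)c1c(Cl)cc(Cl)cc1Cl | intermediate
19 | (1R,2S,4R,5S)-4-(tert-butyldimethylsilyloxy)-5-methyl-2-[(2R)-6-methyl-4-oxohept-5-en-2-yl]cyclohexyl (Z)-2-methylbut-2-enoate | C/C=C(/C)C(=O)O[C@@H]1C[C@H](C)[C@H](O[Si](C)(C)C(C)(C)C)C[C@H]1[C@H](C)CC(=O)C=C(C)C | intermediate
20 | (1R,2S,4R,5S)-4-(tert-butyldimethylsilyloxy)-2-[(2R,4R)-4-hydroxy-6-methylhept-5-en-2-yl]-5-methylcyclohexyl (Z)-2-methylbut-2-enoate | C/C=C(/C)C(=O)O[C@@H]1C[C@H](C)[C@H](O[Si](C)(C)C(C)(C)C)C[C@H]1[C@H](C)C[C@H](C=C(C)C)O | intermediate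
21 | (1R,2S,4R,5S)-2-[(2R,4R)-4-acetoxy-6-methylhept-5-en-2-yl]-4-(tert-butyldimethylsilyloxy)-5-methylcyclohexyl (Z)-2-methylbut-2-enoate | C/C=C(/C)C(=O)O[C@@H]1C[C@H](C)[C@H](O[Si](C)(C)C(C)(C)C)C[C@H]1[C@H](C)C[C@H](C=C(C)C)OC(C)=O | intermediate
22 | (1R,2S,4R,5S)-2-[(2R,4R)-4-acetoxy-6-methylhept-5-en-2-yl]-4-hydroxy-5-methylcyclohexyl (Z)-2-methylbut-2-enoate | C/C=C(/C)C(=O)O[C@@H]1C[C@H](C)[C@H](O)C[C@H]1[C@H](C)C[C@H](C=C(C)C)OC(C)=O | target

**Step count**

Total: 13 steps. Longest linear sequence: 11 steps (steps 3 to 13, from 5); the dienone branch (steps 1 and 2) joins at step 8.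

**Steps most likely to fail**

Step 8. What may go wrong: loss of simple diastereoselection (ul instead of lk approach, giving the C2' epimer), 1,2-addition to the dienone carbonyl, and enolate equilibration by the tert-butoxide formed alongside. Fallback, from 12 back to 15: C2' is set by catalyst control and C2 by equilibration. MeLi (2 equiv) followed by Me3SiCl converts 12 into trimethylsilyl enol ether F1. An imidazolidinone-catalysed (iminium) Mukaiyama–Michael addition of F1 to (E)-but-2-enal 1 gives keto aldehyde F2; the catalyst enantiomer fixes C2' and the epimerisable C2 should settle equatorial. Grignard reagent 2 adds at −78 °C to the aldehyde of F2 in preference to the hindered ring ketone and gives hydroxy ketone F3 as a mixture of carbinol epimers. MnO2 oxidation of F3 gives 15.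

Step 9. What may go wrong: insufficient preference for axial hydride delivery next to the branched equatorial C2 substituent, giving the axial C1 epimer. Fallback, from 15 back to 21: both ketones are reduced under catalyst control with (S)-Me-CBS and catecholborane, the same catalyst enantiomer being matched for 1R and 4'R, to give diol F4. The less hindered allylic C4' hydroxyl is acetylated selectively (Ac2O, 2,4,6-collidine, −20 °C) to monoacetate F5. The ring hydroxyl of F5 is then angeloylated under the conditions of step 10, which gives 21.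

Step 4. What may go wrong: 1,2-reduction of the enone, because C3 lies next to the quaternary ketal carbon, or C-acetylation of the enolate; either would lose the regiochemical marker. Fallback, from 7 back to 9: Rh-catalysed 1,4-hydrosilylation of 7 (Et3SiH, cat. RhCl(PPh3)3) gives triethylsilyl enol ether F6. MeLi cleaves F6 to lithium enolate 8, which is O-acetylated with Ac2O to 9.

**Further compounds**

F1 | step 8 | tert-butyldimethyl{[(1R,6S)-6-methyl-4-(trimethylsilyloxy)cyclohex-3-en-1-yl]oxy}silane | C[Si](C)(C)OC1=CC[C@@H](O[Si](C)(C)C(C)(C)C)[C@@H](C)C1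
F2 | step 8 | (3R)-3-[(1S,4S,5R)-5-(tert-butyldimethylsilyloxy)-4-methyl-2-oxocyclohexyl]butanal | O=C1C[C@H](C)[C@H](O[Si](C)(C)C(C)(C)C)C[C@H]1[C@H](C)CC=O
F3 | step 8 | (2S,4R,5S)-4-(tert-butyldimethylsilyloxy)-2-[(2R)-4-hydroxy-6-methylhept-5-en-2-yl]-5-methylcyclohexan-1-one (both C4' epimers) | O=C1C[C@H](C)[C@H](O[Si](C)(C)C(C)(C)C)C[C@H]1[C@H](C)CC(O)C=C(C)C
F4 | step 9 | (1R,2S,4R,5S)-4-(tert-butyldimethylsilyloxy)-2-[(2R,4R)-4-hydroxy-6-methylhept-5-en-2-yl]-5-methylcyclohexan-1-ol | O[C@@H]1C[C@H](C)[C@H](O[Si](C)(C)C(C)(C)C)C[C@H]1[C@H](C)C[C@H](C=C(C)C)O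
F5 | step 9 | (4R,6R)-6-[(1S,2R,4S,5R)-5-(tert-butyldimethylsilyloxy)-2-hydroxy-4-methylcyclohexyl]-2-methylhept-2-en-4-yl acetate | O[C@@H]1C[C@H](C)[C@H](O[Si](C)(C)C(C)(C)C)C[C@H]1[C@H](C)C[C@H](C=C(C)C)OC(C)=O
F6 | step 4 | triethyl{[(5S)-4,4-dimethoxy-5-methylcyclohex-1-en-1-yl]oxy}silane | CC[Si](CC)(CC)OC1=CCC(OC)(OC)[C@@H](C)C1
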